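No rate constant is given for this flask, so a reckoning has to start from a constant read off the readings of the two runs.

in all of them: substrate 0.10 M
- eta: reagent 0.15 M; free catalyst 2 mM; temperature 25 °C; the very flask that is asked about, followed so far
- beta: reagent 0.15 M; free catalyst 2 mM; temperature 10 °C; run made earlier
- flask: reagent 0.150 M; free catalyst 2.0 mM; temperature 25 °C; time 10 h

| run | time / h | target / % | substrate / % |
|---|---|---|---|
| eta | 2.50 | 34.1 | 1.1 |
| eta | 5.00 | 34.6 | 0 |
| eta | 8.00 | 33.8 | 0.2 |
| eta | 10.0 | 33.8 | 0.4 |
| beta | 5.00 | 18.5 | 23.7 |
| beta | 10.0 | 21.2 | 0.5 |
| beta | 15.0 | 20.1 | 0 |
| beta | 20.0 | 20.1 | 0.2 |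

(readings scatter by 0.5 percentage points)

- target, in percent of the substrate first charged, at 10 h
- the remedy with the largest gain of target, or "none" below 2 percentage points (noon / winter / dusk / dawn / midnight / none)
- target present, with what was taken out counted in, in percent of the substrate first charged, after noon
- target present, with what was taken out counted in, in percent of the substrate first charged, after dawn

- noon: at 10 h raise the temperature by 25 K, then wait 5.0 h
- winter: change nothing and wait 5.0 h more
- dusk: at 10 h add reagent, 50.0% of the amount charged, then wait 5.0 h
- dawn: at 10 h take out 90% of the target then present, then wait 5.0 h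
- midnight: at 10 h add free catalyst, 100% of the amount charged, then wait 5.0 h

- target taken out counts as made
- additions bring no volume worth counting

In the eta run, substrate reads 1.1% at 2.50 h, and target stays within the scatter from there, 34.1% then 33.8%. The own estimate of target at 10 h is therefore 33.8%, and waiting adds nothing. With 0.4% substrate read at 10.0 h, less than one standard deviation, extra reagent or catalyst has hardly any substrate to convert.

The beta run levels off lower than the eta run, and its target reads 21.2% before settling at 20.1%. That fall is weak evidence, but it points to a balance (thermodynamic control) rather than a fixed selectivity. Target over everything that is not target reads 0.511 at 25 °C and 0.252 at 10 °C. This is the carried quantity, the plateau ratio: target over what stands in exchange with it once the flask is at rest, with everything that is not target taken as a first guess at that exchanging material. Between the two temperatures the reading grows to twice its lower value.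

Stretching the same growth over the noon rise gives a ratio of 1.66, which means 62.4% target. For dawn, 30.4% leaves the flask, and putting the plateau share back into the remaining 69.6% gives a total of 53.9%. Noon stands higher than dawn. The weak link is the denominator of the ratio, since part of that material might not exchange.

The forecast says 34.1%, noon, 59% after noon and 54.3% after dawn, on the ground “I assume all non-target material stays in this pool”. Its noon figure lies below the own 62.4%.

The flask gives 33.7%. The best remedy is noon, with a gain of 21 percentage points and 54.6% target, while dawn gains 16 points and reaches 49.6%.

    substrate + catalyst intermediate A → catalyst intermediate B (k = 26.9 M⁻¹ min⁻¹, Ea = 51.0 kJ mol⁻¹)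
    catalyst intermediate B → free catalyst + target (k = 0.803 min⁻¹, Ea = 73.0 kJ mol⁻¹)
    target ⇌ isomer of the product (K = 1.10, k = 0.154 min⁻¹, Ea = 91.0 kJ mol⁻¹, ΔH = −42.0 kJ mol⁻¹)
    reagent + free catalyst → catalyst intermediate A (k = 17.4 M⁻¹ min⁻¹, Ea = 42.0 kJ mol⁻¹)
    substrate + target → side product (k = 0.189 M⁻¹ min⁻¹, Ea = 58.0 kJ mol⁻¹)
    (constants at 25 °C)

At 0.785 h, substrate in the flask went into catalyst intermediate B faster than into side product by a factor of 4.5; side product, which counts as two, stands at 29.2% at 10.0 h outside the exchange, and the plateau ratio of the flask taken against isomer of the product is 0.909, higher than the 0.511 read against all the rest in the eta run. The neighbour charged with 0.025 M of substrate holds 5.78% side product, 44.9% target and 49.4% isomer of the product, a plateau ratio of 0.909 against isomer of the product and 0.814 against all the rest, higher than the 0.511 of the eta run.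

(The earlier runs and the new flask were generated by integration for an exercise; the scatter is artificial.)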